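**Retrosynthetic overview**
- Ring B is made first: 1 + 2 → 3 → 4, where the proline aldol closes ring B and sets C5 and C10 (10-OH cis to 5-CH3).
- Ring A is made second: the five-membered ketone of 5 is enlarged with 6 to six-membered ketone 11 by a one-carbon 1,2-shift that inserts C4 with its methyl group.
- C3–O is set by equatorial hydride delivery (13) and acylated with 14 to give 16.
- C7–C11 is disconnected to 2-iodoenone 18 + 19, joined by a new enantioselective nickel reductive alkenyl–alkyl coupling (20) that sets C11.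
- Ester cleavage of 20 gives target 22.

Numbering: decalin compounds carry eremophilane numbers (C5 and C10 ring fusion; C14 = CH3 on C5, C15 = CH3 on C4; C11–C13 = side chain on C7; "trinor" = without C11–C13); β = face of the C5 methyl group; angeloyl = (2Z)-2-methylbut-2-enoyl.
Assumption: the sense of induction of the new nickel coupling (step 9) is unproven; the ligand antipode that gives 11R is to be chosen by experiment.

Step 1
Reactants: 1 2-methylcyclopentane-1,3-dione; 2 methyl vinyl ketone (but-3-en-2-one)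
Product: 3 2-methyl-2-(3-oxobutyl)cyclopentane-1,3-dione
Conditions: H2O, AcOH (cat.), 70 °C
Reagents that add atoms: none
Why: Michael addition of the enolised 1,3-dione to the enone gives the prochiral triketone; no stereocentre is formed.

Step 2
Reactants: 3 2-methyl-2-(3-oxobutyl)cyclopentane-1,3-dione
Product: 4 (3aS,7aS)-3a-hydroxy-7a-methylhexahydro-1H-indene-1,5(4H)-dione (cis-fused Hajos–Parrish ketol)
Conditions: (S)-proline (3 mol %), DMF, 20 °C; recrystallisation
Reagents that add atoms: none
Why: Hajos–Parrish–Eder–Sauer–Wiechert aldol, in which the proline enamine of the methyl ketone attacks one of the two enantiotopic ring carbonyls to give the 3aS,7aS cis ketol (about 93% ee, upgraded by crystallisation), which forms ring B and fixes C5 and C10 of the target.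

Step 3
Reactants: 4 (3aS,7aS)-3a-hydroxy-7a-methylhexahydro-1H-indene-1,5(4H)-dione
Product: 5 (3aS,7aS)-3a-hydroxy-5,5-dimethoxy-7a-methyloctahydro-1H-inden-1-one
Conditions: HC(OMe)3, MeOH, PPTS (cat.), 20 °C; Et3N quench
Reagents that add atoms: methanol CO; trimethyl orthoformate COC(OC)OC
Why: Acid-catalysed ketalisation is selective for the unhindered six-ring ketone over the neopentyl five-ring ketone, and the mild acid at room temperature does not dehydrate the tertiary aldol; no stereocentre changes.

Step 4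
Reactants: 5 (3aS,7aS)-3a-hydroxy-5,5-dimethoxy-7a-methyloctahydro-1H-inden-1-one; 6 1,1-dibromoethane
Product: 11 (4R,5R,10S)-10-hydroxy-8,8-dimethoxy-11,12,13-trinoreremophilan-3-one, via 1,1-dibromoethyllithium 7 (not isolated), via dibromo dialkoxide adduct 8 (not isolated), via β-oxido carbenoid 9 (not isolated), via dilithium enolate 10 (not isolated)
Conditions: LiN(i-Pr)2, THF, −100 °C; then n-BuLi, −100 → −20 °C; then aq. NH4Cl
Reagents that add atoms: none
Why: One-carbon ring expansion through a β-oxido carbenoid (Taguchi–Nozaki-type anionic 1,2-shift): 7 adds to the only free ketone, Br/Li exchange gives 9, the alkoxide is expected to push the more substituted, electron-richer quaternary carbon onto the carbenoid carbon with loss of LiBr (retention at the migrating carbon, so C5 and C10 are untouched), and enolate 10 is protonated axially, anti to the axial C5 methyl, to give the equatorial 4β-methyl, which is also judged the thermodynamic epimer.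

Step 5
Reactants: 11 (4R,5R,10S)-10-hydroxy-8,8-dimethoxy-11,12,13-trinoreremophilan-3-one
Product: 13 (3S,4R,5R,10S)-3,10-dihydroxy-11,12,13-trinoreremophilan-8-one, via ketal diol 12 (not isolated)
Conditions: LiBH(s-Bu)3 (L-Selectride), THF, −78 °C; then 0.5 M HCl, THF–H2O, 0 → 20 °C
Reagents that add atoms: water O
Why: Ketone reduction by a bulky hydride occurs equatorially because the axial path is blocked by the 1,3-diaxial C5 methyl, giving the axial 3β (3S) alcohol cis to both methyl groups, and the acidic work-up hydrolyses the dimethyl ketal.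

Step 6
Reactants: 13 (3S,4R,5R,10S)-3,10-dihydroxy-11,12,13-trinoreremophilan-8-one; 14 angelic acid ((2Z)-2-methylbut-2-enoic acid)
Product: 16 (3S,4R,5R,10S)-3-angeloyloxy-10-hydroxy-11,12,13-trinoreremophilan-8-one, via angelic 2,4,6-trichlorobenzoic anhydride 15 (not isolated)
Conditions: 2,4,6-Cl3C6H2COCl, Et3N, PhMe, 20 °C; then 13, 60 °C (no DMAP)
Reagents that add atoms: none
Why: Yamaguchi-type mixed-anhydride esterification without a nucleophilic catalyst acylates only the secondary C3 hydroxyl (the tertiary C10 hydroxyl is inert) and avoids the angelate-to-tiglate isomerisation that acylpyridinium intermediates cause.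

Step 7
Reactants: 16 (3S,4R,5R,10S)-3-angeloyloxy-10-hydroxy-11,12,13-trinoreremophilan-8-one
Product: 17 (3S,4R,5R,10S)-3-angeloyloxy-10-hydroxy-11,12,13-trinoreremophil-6-en-8-one
Conditions: IBX, 4-methoxypyridine N-oxide, DMSO, 25 °C
Reagents that add atoms: none
Why: IBX α,β-dehydrogenation of the C8 ketone can only give the 6,7-alkene because C10 carries no hydrogen, and the N-oxide complex allows room temperature so the tertiary β-hydroxy ketone should not dehydrate.

Step 8
Reactants: 17 (3S,4R,5R,10S)-3-angeloyloxy-10-hydroxy-11,12,13-trinoreremophil-6-en-8-one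
Product: 18 (3S,4R,5S,10S)-3-angeloyloxy-10-hydroxy-7-iodo-11,12,13-trinoreremophil-6-en-8-one (same geometry; the C5 descriptor changes only through CIP priority)
Conditions: I2, pyridine, CH2Cl2, 0 → 20 °C
Reagents that add atoms: iodine II
Why: Johnson α-iodination (pyridine conjugate addition, iodination of the enolate, elimination) places iodine on C7, as it does for other 4,4-disubstituted cyclohexenones.

Step 9
Reactants: 18 (3S,4R,5S,10S)-3-angeloyloxy-10-hydroxy-7-iodo-11,12,13-trinoreremophil-6-en-8-one; 19 methyl 2-chloropropanoate (racemic)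
Product: 20 methyl (3S,4R,5R,10S,11R)-3-angeloyloxy-10-hydroxy-8-oxoeremophil-6-en-12-oate
Conditions: NiBr2·diglyme (10 mol %), (4S,4'S)-4,4'-di(heptan-4-yl)-2,2'-bi(2-oxazoline) (12 mol %), Mn powder, NaI, DMA, 0 °C
Reagents that add atoms: none
Why: Proposed new method: an enantioconvergent nickel-catalysed reductive cross-electrophile coupling in which zerovalent nickel on the chiral bi(oxazoline) adds oxidatively to the C7–I bond, halogen abstraction turns 19 into the planar α-ester radical (both enantiomers converge), the radical is captured at nickel and the trivalent alkenyl(alkyl)nickel reductively eliminates in the chiral pocket to form C7–C11 and set 11R under catalyst control, with Mn returning nickel to the zerovalent state; the closest known reaction type is the nickel/bi(oxazoline)-catalysed enantioselective reductive coupling of α-chloro esters with aryl iodides and of benzylic chlorides with alkenyl bromides, which to my knowledge has not been shown for 2-iodoenones.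

Step 10
Reactants: 20 methyl (3S,4R,5R,10S,11R)-3-angeloyloxy-10-hydroxy-8-oxoeremophil-6-en-12-oate
Product: 22 (3S,4R,5R,10S,11R)-3-angeloyloxy-10-hydroxy-8-oxoeremophil-6-en-12-oic acid (CNP0307859.1), via trimethylstannyl ester 21 (not isolated)
Conditions: Me3SnOH, ClCH2CH2Cl, 70 °C; then dilute HCl wash
Reagents that add atoms: trimethyltin hydroxide C[Sn](C)(C)O
Why: Me3SnOH hydrolyses the unhindered methyl ester by acyl–oxygen cleavage under nearly neutral conditions, leaving the hindered conjugated angelate, the epimerisable C11 centre, the 6-ene and the tertiary aldol intact.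

**Compound list**
1 | 2-methylcyclopentane-1,3-dione | CC1C(=O)CCC1=O | starting material
2 | methyl vinyl ketone | CC(=O)C=C | starting material
3 | 2-methyl-2-(3-oxobutyl)cyclopentane-1,3-dione | CC(=O)CCC1(C)C(=O)CCC1=O | intermediate
4 | (3aS,7aS)-3a-hydroxy-7a-methylhexahydro-1H-indene-1,5(4H)-dione | O=C1CC[C@]2(O)CC(=O)CC[C@]12C | intermediate
5 | (3aS,7aS)-3a-hydroxy-5,5-dimethoxy-7a-methyloctahydro-1H-inden-1-one | O=C1CC[C@]2(O)CC(OC)(OC)CC[C@]12C | intermediate
6 | 1,1-dibromoethane | CC(Br)Br | starting material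
7 | 1,1-dibromoethyllithium | [Li]C(C)(Br)Br | intermediate
8 | dilithium (3aS,7aS)-1-(1,1-dibromoethyl)-5,5-dimethoxy-7a-methyloctahydro-1H-indene-1,3a-diolate (C1 epimers) | CC(Br)(Br)C1([O-])CC[C@]2([O-])CC(OC)(OC)CC[C@]12C.[Li+].[Li+] | intermediate
9 | dilithium (3aS,7aS)-1-(1-bromo-1-lithioethyl)-5,5-dimethoxy-7a-methyloctahydro-1H-indene-1,3a-diolate (β-oxido carbenoid) | CC([Li])(Br)C1([O-])CC[C@]2([O-])CC(OC)(OC)CC[C@]12C.[Li+].[Li+] | intermediate
10 | dilithium (5R,10S)-8,8-dimethoxy-11,12,13-trinoreremophil-3-ene-3,10-diolate (C3 enolate, C10 alkoxide) | [Li+].[Li+].[O-]C=1CC[C@]2([O-])CC(OC)(OC)CC[C@]2(C)C=1C | intermediate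
11 | (4R,5R,10S)-10-hydroxy-8,8-dimethoxy-11,12,13-trinoreremophilan-3-one (cis-decalin; 4-CH3, 5-CH3, 10-OH all β) | O=C1CC[C@]2(O)CC(OC)(OC)CC[C@]2(C)[C@H]1C | intermediate
12 | (3S,4R,5R,10S)-8,8-dimethoxy-11,12,13-trinoreremophilane-3,10-diol | O[C@H]1CC[C@]2(O)CC(OC)(OC)CC[C@]2(C)[C@H]1C | intermediate
13 | (3S,4R,5R,10S)-3,10-dihydroxy-11,12,13-trinoreremophilan-8-one | O[C@H]1CC[C@]2(O)CC(=O)CC[C@]2(C)[C@H]1C | intermediate
14 | angelic acid | C/C=C(/C)C(=O)O | starting material
15 | (2Z)-2-methylbut-2-enoic 2,4,6-trichlorobenzoic anhydride | C/C=C(/C)C(=O)OC(=O)c1c(Cl)cc(Cl)cc1Cl | intermediate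
16 | (3S,4R,5R,10S)-3-angeloyloxy-10-hydroxy-11,12,13-trinoreremophilan-8-one | C/C=C(/C)C(=O)O[C@H]1CC[C@]2(O)CC(=O)CC[C@]2(C)[C@H]1C | intermediate
17 | (3S,4R,5R,10S)-3-angeloyloxy-10-hydroxy-11,12,13-trinoreremophil-6-en-8-one | C/C=C(/C)C(=O)O[C@H]1CC[C@]2(O)CC(=O)C=C[C@]2(C)[C@H]1C | intermediate
18 | (3S,4R,5S,10S)-3-angeloyloxy-10-hydroxy-7-iodo-11,12,13-trinoreremophil-6-en-8-one | C/C=C(/C)C(=O)O[C@H]1CC[C@]2(O)CC(=O)C(I)=C[C@]2(C)[C@H]1C | intermediate
19 | methyl 2-chloropropanoate (racemic) | CC(Cl)C(=O)OC | starting material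
20 | methyl (3S,4R,5R,10S,11R)-3-angeloyloxy-10-hydroxy-8-oxoeremophil-6-en-12-oate | C/C=C(/C)C(=O)O[C@H]1CC[C@]2(O)CC(=O)C([C@@H](C)C(=O)OC)=C[C@]2(C)[C@H]1C | intermediate
21 | trimethylstannyl (3S,4R,5R,10S,11R)-3-angeloyloxy-10-hydroxy-8-oxoeremophil-6-en-12-oate | C/C=C(/C)C(=O)O[C@H]1CC[C@]2(O)CC(=O)C([C@@H](C)C(=O)O[Sn](C)(C)C)=C[C@]2(C)[C@H]1C | intermediate
22 | (3S,4R,5R,10S,11R)-3-angeloyloxy-10-hydroxy-8-oxoeremophil-6-en-12-oic acid | C/C=C(/C)C(=O)O[C@H]1CC[C@]2(O)CC(=O)C([C@@H](C)C(=O)O)=C[C@]2(C)[C@H]1C | target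

**Totals**
Total step count: 10. Longest linear sequence: 10 (2, 6, 14 and 19 are bought).

**Steps most likely to fail**

Step 4 (ring expansion). The risks are slow addition of 7 to the neopentyl ketone and migration of the CH2 carbon instead of the quaternary carbon; I am not certain of the migration preference for this carbenoid. Fallback, from 5 back to 11, by the selenium-based ring enlargement: 1,1-bis(methylselanyl)ethane F1 (from acetaldehyde and methaneselenol, ZnCl2) is cleaved with n-BuLi (THF, −78 °C) to 1-(methylselanyl)ethyllithium F2, which adds to the ketone of 5 to give β-hydroxy selenide F3. AgBF4 on Al2O3 in CH2Cl2 then ionises the C–Se bond, and in this cationic semipinacol shift the more substituted carbon migrates, giving 11 after equilibration at C4.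

Step 9 (new nickel coupling). The risks are hydrodeiodination of 18, homocoupling, and low or mismatched control at C11. Fallback, from 18 back to 20, by known palladium chemistry: Zn dust inserts into methyl 2-bromopropanoate to give the Reformatsky reagent bromo(1-methoxy-1-oxopropan-2-yl)zinc F6. Pd2(dba)3/XPhos-catalysed Negishi-type coupling with 18 (THF, 20 °C) gives 20 together with its 11S epimer F7 (about 1:1), and the two are separated by preparative HPLC.

Step 7 (dehydrogenation). The risks are dehydration of the tertiary β-hydroxy ketone to the cross-conjugated dienone and slow enolisation. Fallback, from 16 back to 17, by Saegusa–Ito oxidation: Me3SiOTf/Et3N (CH2Cl2, −78 → 0 °C) gives the 8,10-bis(trimethylsilyloxy)-7-ene F4; Pd(OAc)2 (MeCN, 20 °C) gives the 10-O-trimethylsilyl enone F5; citric acid in MeOH removes the silyl ether to give 17.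

**Further compounds**
F1 | step 4 | 1,1-bis(methylselanyl)ethane | CC([Se]C)[Se]C
F2 | step 4 | 1-(methylselanyl)ethyllithium | [Li]C(C)[Se]C
F3 | step 4 | (3aS,7aS)-5,5-dimethoxy-7a-methyl-1-[1-(methylselanyl)ethyl]octahydro-1H-indene-1,3a-diol | C[Se]C(C)C1(O)CC[C@]2(O)CC(OC)(OC)CC[C@]12C
F4 | step 7 | (3S,4R,5R,10S)-3-angeloyloxy-8,10-bis(trimethylsilyloxy)-11,12,13-trinoreremophil-7-ene | C/C=C(/C)C(=O)O[C@H]1CC[C@]2(O[Si](C)(C)C)CC(O[Si](C)(C)C)=CC[C@]2(C)[C@H]1C
F5 | step 7 | (3S,4R,5R,10S)-3-angeloyloxy-10-(trimethylsilyloxy)-11,12,13-trinoreremophil-6-en-8-one | C/C=C(/C)C(=O)O[C@H]1CC[C@]2(O[Si](C)(C)C)CC(=O)C=C[C@]2(C)[C@H]1C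
F6 | step 9 | bromo(1-methoxy-1-oxopropan-2-yl)zinc | COC(=O)C(C)[Zn]Br
F7 | step 9 | methyl (3S,4R,5R,10S,11S)-3-angeloyloxy-10-hydroxy-8-oxoeremophil-6-en-12-oate | C/C=C(/C)C(=O)O[C@H]1CC[C@]2(O)CC(=O)C([C@H](C)C(=O)OC)=C[C@]2(C)[C@H]1C
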